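## Retrosynthetic overview

1. The plan rests on furan-ring atoms O1, C2 and C3 and the formyl carbon on C3. These four atoms are read back into an ortho-(arylethynyl)aryl methoxymethyl ether: the alkyne carbons are C2 and C3, the aryl ether oxygen is O1, and the OCH2 carbon of the acetal is the future CHO carbon.
2. Endgame: C3–CHO comes from C3–CH2OMe by benzylic oxidation, C4–OH from its acetate, and the ring-B phenol and the tertiary alcohol from silyl ethers.
3. Key disconnection: O1–C2 and C3–CH2 are made together in one PtCl2-catalysed cycloisomerisation. The furan is the only ring built; the benzo ring (ring A) and the 2-aryl ring (ring B) are bought.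
4. The diarylalkyne comes from a Sonogashira coupling of a ring-A iodide with a ring-B arylacetylene made from 4-bromo-3-methoxyphenol.
5. The ring-A iodide comes from 5-methoxyresorcinol by formylation. Chelation to the formyl group tells the two hydroxyls apart (free OH to MOM, chelated OH later to acetate). The formyl group is then grown into the 3-hydroxy-3-methylbutyl chain, which avoids an unselective C-prenylation.

Key step: step 13

Remark: the target has no stereocentre, and the E geometry of the cinnamate made in step 3 is the only stereodescriptor in the route and is erased in step 4.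

## Route

Step 1
Reactants: 1 5-methoxyresorcinol
Product: 3 2,4-dihydroxy-6-methoxybenzaldehyde, via aryl iminium chloride 2 (not isolated)
Conditions: POCl3 (1.2 equiv), DMF (1.5 equiv), MeCN, 0 °C → rt; then H2O, 50 °C
Reagents that add atoms: N,N-dimethylformamide, CN(C)C=O; water, O
Why: Vilsmeier–Haack formylation: the chloroiminium ion made from DMF and POCl3 should attack one of the two equivalent ring positions para to one hydroxyl and ortho to the other, the site that 3,5-dioxygenated phenols prefer over the crowded position between the two hydroxyls, and water then hydrolyses iminium salt 2 to the aldehyde, any minor 2,6-dihydroxy isomer being removed by crystallisation.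

Step 2
Reactants: 3 2,4-dihydroxy-6-methoxybenzaldehyde
Product: 4 2-hydroxy-6-methoxy-4-(methoxymethoxy)benzaldehyde
Conditions: MOMCl (1.05 equiv), i-Pr2NEt (1.5 equiv), CH2Cl2, 0 °C
Reagents that add atoms: chloromethyl methyl ether, COCCl
Why: Selective O-alkylation (Williamson-type acetal ether formation): the 2-OH is tied up in a hydrogen bond to the formyl oxygen and is far less nucleophilic, so one equivalent of MOMCl should go to the free 4-OH, the oxygen that later becomes O1.

Step 3
Reactants: 4 2-hydroxy-6-methoxy-4-(methoxymethoxy)benzaldehyde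
Product: 5 methyl (E)-3-[2-hydroxy-6-methoxy-4-(methoxymethoxy)phenyl]prop-2-enoate
Conditions: Ph3P=CHCO2Me (1.3 equiv), toluene, 80 °C
Reagents that add atoms: methyl (triphenylphosphoranylidene)acetate, COC(=O)C=P(c1ccccc1)(c1ccccc1)c1ccccc1
Why: Wittig olefination with a stabilised ylide, which tolerates the free phenol and should give mainly the E-cinnamate; any Z-ester closes to the corresponding coumarin, which passes through steps 4 and 5 to the same product.

Step 4
Reactants: 5 methyl (E)-3-[2-hydroxy-6-methoxy-4-(methoxymethoxy)phenyl]prop-2-enoate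
Product: 6 methyl 3-[2-hydroxy-6-methoxy-4-(methoxymethoxy)phenyl]propanoate
Conditions: H2 (1 atm), 10% Pd/C, EtOAc, rt
Reagents that add atoms: none
Why: Catalytic hydrogenation of a conjugated alkene under neutral conditions leaves the acetal, the aryl ethers and the ester untouched, and it is placed here because neither the iodide nor the alkyne of later steps would survive it.

Step 5
Reactants: 6 methyl 3-[2-hydroxy-6-methoxy-4-(methoxymethoxy)phenyl]propanoate
Product: 8 2-(3-hydroxy-3-methylbutyl)-3-methoxy-5-(methoxymethoxy)phenol, via methyl ketone 7 (not isolated)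
Conditions: MeMgBr (4.5 equiv), THF, 0 °C → rt; then aq. NH4Cl
Reagents that add atoms: methylmagnesium bromide, C[Mg]Br
Why: Double Grignard addition to an ester: the first equivalent deprotonates the phenol, two more convert the ester by way of ketone 7 into the tertiary carbinol, and the acetal is inert to the reagent.

Step 6
Reactants: 8 2-(3-hydroxy-3-methylbutyl)-3-methoxy-5-(methoxymethoxy)phenol
Product: 9 2-(3-hydroxy-3-methylbutyl)-6-iodo-3-methoxy-5-(methoxymethoxy)phenol
Conditions: NIS (1.0 equiv), CH2Cl2, −20 → 0 °C, dark
Reagents that add atoms: N-iodosuccinimide, O=C1CCC(=O)N1I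
Why: Electrophilic aromatic iodination: of the two free ring positions the one between OH and OMOM is ortho to the free hydroxyl and para to the methoxy group and can receive iodine from hydroxyl-bound NIS in a non-polar solvent, whereas the other lies between two ether groups, one of which (the methoxy group) is pushed towards it by the neighbouring alkyl chain, the same ortho preference that 3,5-dialkoxyphenols show.

Step 7
Reactants: 9 2-(3-hydroxy-3-methylbutyl)-6-iodo-3-methoxy-5-(methoxymethoxy)phenol
Product: 10 2-(3-hydroxy-3-methylbutyl)-6-iodo-3-methoxy-5-(methoxymethoxy)phenyl acetate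
Conditions: Ac2O (1.2 equiv), DMAP (5 mol %), pyridine, 0 °C → rt
Reagents that add atoms: acetic anhydride, CC(=O)OC(C)=O
Why: Nucleophile-catalysed acylation: the phenol reacts much faster than the tertiary alcohol with a slight excess of anhydride, and the ester takes away the nucleophilicity of the oxygen that must not close the furan.

Step 8
Reactants: 10 2-(3-hydroxy-3-methylbutyl)-6-iodo-3-methoxy-5-(methoxymethoxy)phenyl acetate
Product: 11 6-iodo-3-methoxy-5-(methoxymethoxy)-2-[3-methyl-3-(triethylsilyloxy)butyl]phenyl acetate
Conditions: TESOTf (1.2 equiv), 2,6-lutidine (2 equiv), CH2Cl2, −78 → −20 °C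
Reagents that add atoms: triethylsilyl trifluoromethanesulfonate, CC[Si](CC)(CC)OS(=O)(=O)C(F)(F)F
Why: Silylation of a hindered tertiary alcohol with a silyl triflate and a non-nucleophilic base; low temperature and near-stoichiometric triflate keep the aryl acetal from exchanging, and the acetate and iodide are inert.

Step 9
Reactants: 12 4-bromo-3-methoxyphenol
Product: 13 (4-bromo-3-methoxyphenoxy)triisopropylsilane
Conditions: TIPSCl (1.1 equiv), imidazole (2 equiv), DMF, rt
Reagents that add atoms: chlorotriisopropylsilane, CC(C)[Si](Cl)(C(C)C)C(C)C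
Why: Imidazole-promoted silylation of a phenol; the bulky triisopropylsilyl group is chosen because it has to outlast carbonate in methanol, amines, PtCl2 and DDQ.

Step 10
Reactants: 13 (4-bromo-3-methoxyphenoxy)triisopropylsilane
Product: 14 {3-methoxy-4-[(trimethylsilyl)ethynyl]phenoxy}triisopropylsilane
Conditions: HC≡CSiMe3 (1.3 equiv), PdCl2(PhCN)2 (3 mol %), [HP(t-Bu)3]BF4 (6 mol %), CuI (2 mol %), i-Pr2NH (1.5 equiv), dioxane, rt
Reagents that add atoms: ethynyltrimethylsilane, C#C[Si](C)(C)C
Why: Sonogashira coupling; the electron-rich, ortho-substituted aryl bromide is slow in oxidative addition, which the bulky, electron-rich phosphine P(t-Bu)3 on zerovalent palladium overcomes at room temperature.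

Step 11
Reactants: 14 {3-methoxy-4-[(trimethylsilyl)ethynyl]phenoxy}triisopropylsilane
Product: 15 (4-ethynyl-3-methoxyphenoxy)triisopropylsilane
Conditions: K2CO3 (0.2 equiv), MeOH/CH2Cl2, 0 °C → rt
Reagents that add atoms: none
Why: Base-catalysed protodesilylation of the alkynyl C–Si bond by methoxide, which is much faster than attack at the hindered aryl triisopropylsilyl ether.

Step 12
Reactants: 11 6-iodo-3-methoxy-5-(methoxymethoxy)-2-[3-methyl-3-(triethylsilyloxy)butyl]phenyl acetate; 15 (4-ethynyl-3-methoxyphenoxy)triisopropylsilane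
Product: 16 3-methoxy-6-{[2-methoxy-4-(triisopropylsilyloxy)phenyl]ethynyl}-5-(methoxymethoxy)-2-[3-methyl-3-(triethylsilyloxy)butyl]phenyl acetate
Conditions: PdCl2(PPh3)2 (5 mol %), CuI (10 mol %), Et3N/DMF 1:2 (dry, degassed), 50 °C, slow addition of 15 (1.2 equiv)
Reagents that add atoms: none
Why: Sonogashira coupling of an aryl iodide flanked by two oxygen substituents, a known if slow substrate class; a tertiary amine in dry medium cannot aminolyse the acetate, so no free phenol arises that could cyclise through the wrong oxygen, and degassing together with slow addition of 15 holds back alkyne homocoupling.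

Step 13
Reactants: 16 3-methoxy-6-{[2-methoxy-4-(triisopropylsilyloxy)phenyl]ethynyl}-5-(methoxymethoxy)-2-[3-methyl-3-(triethylsilyloxy)butyl]phenyl acetate
Product: 17 6-methoxy-3-(methoxymethyl)-2-[2-methoxy-4-(triisopropylsilyloxy)phenyl]-5-[3-methyl-3-(triethylsilyloxy)butyl]-1-benzofuran-4-yl acetate
Conditions: PtCl2 (10 mol %), CO (1 atm), 4 Å MS, toluene, 80 °C
Reagents that add atoms: none
Why: PtCl2, made more electrophilic by CO, binds the diarylalkyne, and the aryl oxygen of the methoxymethyl ether adds anti to the metal at the alkyne carbon bearing ring B in a 5-endo-dig closure that forms O1–C2 and leaves an oxonium ion next to a C3–Pt bond. The oxonium ion sheds the oxygen-stabilised cation CH2=OMe+, which the metal-bearing carbon C3 picks up, so that C3–CH2 forms and divalent platinum is released, in all an isomerisation with a formal 1,3-shift from oxygen to carbon. This is the known platinum-catalysed carboalkoxylation of ortho-alkynylphenyl acetals and alkoxymethyl ethers to 2,3-disubstituted benzofurans, applied here to a more crowded diarylalkyne. Three oxygens flank the alkyne: the acetate oxygen on the future C4 is delocalised into its carbonyl group and does not add, and addition of the ring-B methoxy oxygen is reversible and unproductive because a methyl cation cannot leave, so only the acetal path goes forward. The donor groups of ring B (ortho-OMe, para-OTIPS) polarise the alkyne so that the carbon that becomes C2 is the electrophilic one, and the returning cation goes to C3 because that carbon carries the metal. No stereocentre is formed, and dry toluene over sieves is needed so that the C3–Pt bond is not protonated before the cation returns.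

Step 14
Reactants: 17 6-methoxy-3-(methoxymethyl)-2-[2-methoxy-4-(triisopropylsilyloxy)phenyl]-5-[3-methyl-3-(triethylsilyloxy)butyl]-1-benzofuran-4-yl acetate
Product: 18 3-formyl-6-methoxy-2-[2-methoxy-4-(triisopropylsilyloxy)phenyl]-5-[3-methyl-3-(triethylsilyloxy)butyl]-1-benzofuran-4-yl acetate
Conditions: DDQ (1.5 equiv), CH2Cl2/pH 7 buffer 10:1, 0 °C → rt
Reagents that add atoms: water, O
Why: DDQ oxidation of an electron-rich benzylic methyl ether: hydride is abstracted from the C3–CH2 group, the only C–H flanked both by an ether oxygen and by the enol-ether system O1–C2=C3 extended by donor ring B, water adds to the oxocarbenium ion, the hemiacetal collapses to aldehyde and methanol, and the new formyl group deactivates the ring system against further oxidation.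

Step 15
Reactants: 18 3-formyl-6-methoxy-2-[2-methoxy-4-(triisopropylsilyloxy)phenyl]-5-[3-methyl-3-(triethylsilyloxy)butyl]-1-benzofuran-4-yl acetate
Product: 19 4-hydroxy-6-methoxy-2-[2-methoxy-4-(triisopropylsilyloxy)phenyl]-5-[3-methyl-3-(triethylsilyloxy)butyl]-1-benzofuran-3-carbaldehyde
Conditions: K2CO3 (0.3 equiv), MeOH/THF, 0 °C → rt
Reagents that add atoms: none
Why: Base-catalysed transesterification of an aryl acetate, far faster than attack on either silyl ether, and the non-enolisable aldehyde is indifferent to carbonate; early loss of the aryl silyl group would do no harm since it falls in the next step.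

Step 16
Reactants: 19 4-hydroxy-6-methoxy-2-[2-methoxy-4-(triisopropylsilyloxy)phenyl]-5-[3-methyl-3-(triethylsilyloxy)butyl]-1-benzofuran-3-carbaldehyde
Product: 20 Ebenfuran VI
Conditions: TBAF (3 equiv), AcOH (3 equiv), THF, 0 → 40 °C
Reagents that add atoms: none
Why: Fluoride-induced cleavage of both Si–O bonds, driven by the strong Si–F bond; acetic acid buffers the alkoxide and phenoxides so that the aldehyde sees no strong base, and no strong acid is present that could dehydrate the tertiary alcohol or close it onto the C4 hydroxyl as a chroman.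

## Compound list

1 | 5-methoxyresorcinol | COc1cc(O)cc(O)c1 | starting material
2 | [(2,4-dihydroxy-6-methoxyphenyl)methylidene]dimethylammonium chloride | COc1cc(O)cc(O)c1C=[N+](C)C.[Cl-] | intermediate
3 | 2,4-dihydroxy-6-methoxybenzaldehyde | COc1cc(O)cc(O)c1C=O | intermediate
4 | 2-hydroxy-6-methoxy-4-(methoxymethoxy)benzaldehyde | COCOc1cc(O)c(C=O)c(OC)c1 | intermediate
5 | methyl (E)-3-[2-hydroxy-6-methoxy-4-(methoxymethoxy)phenyl]prop-2-enoate | COCOc1cc(O)c(/C=C/C(=O)OC)c(OC)c1 | intermediate
6 | methyl 3-[2-hydroxy-6-methoxy-4-(methoxymethoxy)phenyl]propanoate | COCOc1cc(O)c(CCC(=O)OC)c(OC)c1 | intermediate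
7 | 4-[2-hydroxy-6-methoxy-4-(methoxymethoxy)phenyl]butan-2-one (present as its magnesium phenoxide) | COCOc1cc(O)c(CCC(C)=O)c(OC)c1 | intermediate
8 | 2-(3-hydroxy-3-methylbutyl)-3-methoxy-5-(methoxymethoxy)phenol | COCOc1cc(O)c(CCC(C)(C)O)c(OC)c1 | intermediate
9 | 2-(3-hydroxy-3-methylbutyl)-6-iodo-3-methoxy-5-(methoxymethoxy)phenol | COCOc1cc(OC)c(CCC(C)(C)O)c(O)c1I | intermediate
10 | 2-(3-hydroxy-3-methylbutyl)-6-iodo-3-methoxy-5-(methoxymethoxy)phenyl acetate | COCOc1cc(OC)c(CCC(C)(C)O)c(OC(C)=O)c1I | intermediate
11 | 6-iodo-3-methoxy-5-(methoxymethoxy)-2-[3-methyl-3-(triethylsilyloxy)butyl]phenyl acetate | COCOc1cc(OC)c(CCC(C)(C)O[Si](CC)(CC)CC)c(OC(C)=O)c1I | intermediate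
12 | 4-bromo-3-methoxyphenol | COc1cc(O)ccc1Br | starting material
13 | (4-bromo-3-methoxyphenoxy)triisopropylsilane | COc1cc(O[Si](C(C)C)(C(C)C)C(C)C)ccc1Br | intermediate
14 | {3-methoxy-4-[(trimethylsilyl)ethynyl]phenoxy}triisopropylsilane | COc1cc(O[Si](C(C)C)(C(C)C)C(C)C)ccc1C#C[Si](C)(C)C | intermediate
15 | (4-ethynyl-3-methoxyphenoxy)triisopropylsilane | C#Cc1ccc(O[Si](C(C)C)(C(C)C)C(C)C)cc1OC | intermediate
16 | 3-methoxy-6-{[2-methoxy-4-(triisopropylsilyloxy)phenyl]ethynyl}-5-(methoxymethoxy)-2-[3-methyl-3-(triethylsilyloxy)butyl]phenyl acetate | COCOc1cc(OC)c(CCC(C)(C)O[Si](CC)(CC)CC)c(OC(C)=O)c1C#Cc1ccc(O[Si](C(C)C)(C(C)C)C(C)C)cc1OC | intermediate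
17 | 6-methoxy-3-(methoxymethyl)-2-[2-methoxy-4-(triisopropylsilyloxy)phenyl]-5-[3-methyl-3-(triethylsilyloxy)butyl]-1-benzofuran-4-yl acetate | COCc1c(-c2ccc(O[Si](C(C)C)(C(C)C)C(C)C)cc2OC)oc2cc(OC)c(CCC(C)(C)O[Si](CC)(CC)CC)c(OC(C)=O)c12 | intermediate
18 | 3-formyl-6-methoxy-2-[2-methoxy-4-(triisopropylsilyloxy)phenyl]-5-[3-methyl-3-(triethylsilyloxy)butyl]-1-benzofuran-4-yl acetate | O=Cc1c(-c2ccc(O[Si](C(C)C)(C(C)C)C(C)C)cc2OC)oc2cc(OC)c(CCC(C)(C)O[Si](CC)(CC)CC)c(OC(C)=O)c12 | intermediate
19 | 4-hydroxy-6-methoxy-2-[2-methoxy-4-(triisopropylsilyloxy)phenyl]-5-[3-methyl-3-(triethylsilyloxy)butyl]-1-benzofuran-3-carbaldehyde | O=Cc1c(-c2ccc(O[Si](C(C)C)(C(C)C)C(C)C)cc2OC)oc2cc(OC)c(CCC(C)(C)O[Si](CC)(CC)CC)c(O)c12 | intermediate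
20 | Ebenfuran VI, 4-hydroxy-5-(3-hydroxy-3-methylbutyl)-2-(4-hydroxy-2-methoxyphenyl)-6-methoxy-1-benzofuran-3-carbaldehyde | COc1cc(O)ccc1-c1oc2cc(OC)c(CCC(C)(C)O)c(O)c2c1C=O | target

## Step count and risks

Total step count: 16. Longest linear sequence: 13 (steps 1–8 and 12–16).

Steps most likely to fail:

**Step 13.** Crowding between the peri acetate and ring B may slow the return of the methoxymethyl cation. The cation could then escape from the ion pair, and the C3–Pt bond could be protonated, so that the one-carbon unit is lost. Hydration of the activated alkyne is a second drain.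

The fallback sets out from 16 and returns at 18. Electrophilic iodocyclisation of the ortho-alkynylaryl acetal ether (I2, NaHCO3, CH2Cl2, rt) should close the same O1–C2 bond. The acetal oxonium ion fragments faster than iodide can demethylate an oxonium ion formed from the ring-B methoxy group. This should give 3-iodo-6-methoxy-2-[2-methoxy-4-(triisopropylsilyloxy)phenyl]-5-[3-methyl-3-(triethylsilyloxy)butyl]-1-benzofuran-4-yl acetate F1. Palladium-catalysed reductive carbonylation of F1 under neutral conditions (Pd(PPh3)4, CO, slow addition of Bu3SnH, THF, 50 °C) then puts the formyl group on C3. This delivers 18 directly and makes step 14 unnecessary.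

**Step 14.** Oxidative degradation or coupling of the very electron-rich 2-arylbenzofuran may occur. Competing hydride abstraction at the benzylic CH2 on C5 and acid-induced loss of the triethylsilyl group may also accompany the wanted oxidation.

The fallback sets out from 17 and returns at 18. It replaces hydride abstraction by ionisation and displacement. Bromodimethylborane (1.1 equiv, CH2Cl2, −78 °C) should exchange the most ionisable ether, the C3–CH2OMe group, for bromide. This gives 3-(bromomethyl)-6-methoxy-2-[2-methoxy-4-(triisopropylsilyloxy)phenyl]-5-[3-methyl-3-(triethylsilyloxy)butyl]-1-benzofuran-4-yl acetate F2, which is used crude. A Kornblum-type oxidation with N-methylmorpholine N-oxide (MeCN, 4 Å MS, rt) converts F2 into 18.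

**Step 6.** Site selectivity between the two free ring positions may be poor, and a second iodination of the activated phenol may occur.

The fallback sets out from 4 and returns at 9. It moves the iodination to the aldehyde stage. 2-Hydroxy-4,6-dialkoxyaryl carbonyl compounds are known to be iodinated next to the chelated hydroxyl, and the formyl group tempers the ring against a second iodination.
- BnMe3NICl2 with NaHCO3 in CH2Cl2/MeOH should give 2-hydroxy-3-iodo-6-methoxy-4-(methoxymethoxy)benzaldehyde F3.
- Wittig olefination as in step 3 gives methyl (E)-3-[2-hydroxy-3-iodo-6-methoxy-4-(methoxymethoxy)phenyl]prop-2-enoate F4.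
- Diimide reduction (2-nitrobenzenesulfonylhydrazide, Et3N, CH2Cl2, rt) spares the C–I bond and gives methyl 3-[2-hydroxy-3-iodo-6-methoxy-4-(methoxymethoxy)phenyl]propanoate F5.
- MeMgBr in THF at 0 °C does not exchange with an electron-rich aryl iodide at that temperature. It leads by way of 4-[2-hydroxy-3-iodo-6-methoxy-4-(methoxymethoxy)phenyl]butan-2-one F6 to 9.

Further compounds
F1 | step 13 | 3-iodo-6-methoxy-2-[2-methoxy-4-(triisopropylsilyloxy)phenyl]-5-[3-methyl-3-(triethylsilyloxy)butyl]-1-benzofuran-4-yl acetate | Ic1c(-c2ccc(O[Si](C(C)C)(C(C)C)C(C)C)cc2OC)oc2cc(OC)c(CCC(C)(C)O[Si](CC)(CC)CC)c(OC(C)=O)c12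
F2 | step 14 | 3-(bromomethyl)-6-methoxy-2-[2-methoxy-4-(triisopropylsilyloxy)phenyl]-5-[3-methyl-3-(triethylsilyloxy)butyl]-1-benzofuran-4-yl acetate | BrCc1c(-c2ccc(O[Si](C(C)C)(C(C)C)C(C)C)cc2OC)oc2cc(OC)c(CCC(C)(C)O[Si](CC)(CC)CC)c(OC(C)=O)c12
F3 | step 6 | 2-hydroxy-3-iodo-6-methoxy-4-(methoxymethoxy)benzaldehyde | COCOc1cc(OC)c(C=O)c(O)c1I
F4 | step 6 | methyl (E)-3-[2-hydroxy-3-iodo-6-methoxy-4-(methoxymethoxy)phenyl]prop-2-enoate | COCOc1cc(OC)c(/C=C/C(=O)OC)c(O)c1I
F5 | step 6 | methyl 3-[2-hydroxy-3-iodo-6-methoxy-4-(methoxymethoxy)phenyl]propanoate | COCOc1cc(OC)c(CCC(=O)OC)c(O)c1I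
F6 | step 6 | 4-[2-hydroxy-3-iodo-6-methoxy-4-(methoxymethoxy)phenyl]butan-2-one | COCOc1cc(OC)c(CCC(C)=O)c(O)c1I
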